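The readings were computed for substances that don't exist; the scatter is artificial.

| flask | D | remark | time |
|---|---|---|---|
| north | 0.15 M | the very flask that is asked about, followed so far |  |
| flask | 0.15 M |  | 12 h |

north run (percent of the D charged)

| time / h | E / % | G / % | D / % |
|---|---|---|---|
| 0.333 | 14.5 | 49.6 | 11.8 |
| 0.833 | 6.1 | 80.2 | 3.5 |
| 1.50 | 4.4 | 87.8 | 2.3 |
| 2.50 | 4.0 | 87.8 | 1.6 |

(readings scatter by 0.3 percentage points)

* how much E there is at 12 h, in percent of the D charged
* how much G there is at 12 h, in percent of the D charged

- steps that have been proposed: E <-> Q; E <-> G; D <-> E

Take time first: the last reading stands at 2.50 h and the question at 12 h, so ask what can still move. The proposed steps join E to Q, to G and to D, each both ways, and Q is the gap in the balance. Divide the rate from E to G by the rate back and time drops out: the two are equal at one value of G over E. G reads 87.8% at 1.50 h and 87.8% at 2.50 h, so take the last pair as that point. Call it the lock, G over E at the last reading, 21.9, the mark of thermodynamic control. It rests on a small E reading of 4.0%, good to 0.3 percentage points.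

Now solve two extreme flasks. In the frozen flask nothing moves after 2.50 h, and G stays 87.8%. In the drained flask D goes to nothing and its 1.6% is shared in proportion over E, Q and G, which gives G 89.2%. Put the real flask between them: D fell 0.7 points over the last interval, yet D and E are joined both ways, so D can stop short of nothing. My own reckoning takes the middle, G 88.5%, and the lock then gives E 4.03%.

The forecast says E 3.9%, less than mine, and G 88.3%, close to mine, holding that G “has essentially reached equilibrium with E”.

At 12 h the flask gives E 3.83% and G 88.2%, and the forecast held.

    E ⇌ Q (K = 1.60, k = 0.0180 s⁻¹)
    E ⇌ G (K = 23.0, k = 0.00270 s⁻¹)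
    D ⇌ E (K = 2.10, k = 0.00270 s⁻¹)

Divide that G by the lock: E comes to 4.02% against the 3.83% found, a gap of 0.18 points. Take the same flask read at 50 h, with its amounts and temperature unchanged. It holds G 88.2%, so the lock gives E 4.02%, and the flask holds E 3.83%.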